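**Strategy**

With the quinone ring numbered C1 (C=O beside the chain), C2 (OH), C3 (CH3), C4 (C=O), C5 (H), C6 (nonadecyl), the oxygens on C2 and C4 flank C3 in the 1,3-pattern of a 2-methyl-5-alkylresorcinol. The ring is therefore built by a Michael–Claisen [4+2] annulation: dimethyl malonate, an acetate unit supplying C5 and C4, joins tetracos-4-yn-3-one, which supplies C6, C1, C2 and C3, forming the C5–C6 and C3–C4 bonds in one operation and delivering the arene directly. The precursor is thus an acyclic alkynyl ethyl ketone. The auxiliary ester on C5 is then excised and C1 is oxidized last.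

Key step: step 3

Remark: the target is achiral, so no stereocentre has to be set; ring atoms are numbered as in the paragraph above.

**Route**

Step 1
Reactants: 1 1-bromononadecane; 2 lithium acetylide ethylenediamine complex
Product: 3 henicos-1-yne
Conditions: LiC≡CH·H2NCH2CH2NH2 (1.5 equiv), DMSO/THF, 10 °C → rt
Reagents that add atoms: lithium acetylide ethylenediamine complex 2, [Li+].[C-]#C.NCCN
Why: SN2 alkylation of an acetylide by a primary bromide; the dipolar aprotic medium favours substitution over elimination and excess acetylide prevents dialkylation.

Step 2
Reactants: 3 henicos-1-yne; 4 N-methoxy-N-methylpropanamide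
Product: 7 tetracos-4-yn-3-one, via alkynyllithium 5 (not isolated), via tetrahedral adduct 6 (not isolated)
Conditions: n-BuLi, THF, −78 °C; then 4, −78 → 0 °C; cold 1 M HCl
Reagents that add atoms: N-methoxy-N-methylpropanamide 4, CCC(=O)N(C)OC
Why: Weinreb ketone synthesis; the N,O-chelated adduct 6 survives until the quench, so no second addition should occur, and the acidic quench protonates the released amine before it can add to the ynone.

Step 3
Reactants: 7 tetracos-4-yn-3-one; 8 dimethyl malonate
Product: 10 methyl 2,4-dihydroxy-3-methyl-6-nonadecylbenzoate, via Michael adduct 9 (not isolated)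
Conditions: 8 (1.5 equiv), NaOMe (3 equiv), MeOH/THF, 0 °C → reflux; then 1 M HCl
Reagents that add atoms: dimethyl malonate 8, COC(=O)CC(=O)OC
Why: Sodiomalonate adds in conjugate fashion to the electrophilic alkyne carbon of 7 that carries the chain (first C–C bond, adduct 9), proton transfer then gives the enolate at the CH2 of the ethyl ketone, which acylates one malonate ester with loss of methoxide (second C–C bond), and the cyclohexadienone so formed enolizes to the aromatic resorcylate, held as its phenoxide. The closest known reaction type is the Michael–Claisen (Michael–Dieckmann) annulation of malonates with alkynyl or alkenyl ketones used for β-resorcylates and 5-alkylresorcinols. The ring closes in a 6-(enolendo)-exo-trig mode, and no stereocentre is created. Regiochemistry needs no control element beyond the polarity of 7, since only its β-alkyne carbon is electrophilic and only the ethyl CH2 can reach an ester through a six-membered transition state, so the methyl group must end between the two hydroxyls and the chain meta to both. The selectivity that is needed is C- over O-acylation: closure through the enolate oxygen to a 2-pyranone is reversible under excess methoxide, whereas C-acylation is driven forward by aromatization and phenoxide formation, and the alkene geometry of 9 equilibrates through its delocalized anion.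

Step 4
Reactants: 10 methyl 2,4-dihydroxy-3-methyl-6-nonadecylbenzoate
Product: 12 2-methyl-5-nonadecylbenzene-1,3-diol, via resorcylic acid 11 (not isolated)
Conditions: KOH, H2O/ethylene glycol, 120 °C, N2; then HCl to pH 1, 90 °C
Reagents that add atoms: none
Why: Saponification followed by protodecarboxylation of the 2,4-dihydroxybenzoic acid 11, which should lose CO2 readily through ipso-protonation of the electron-rich ring; the inert atmosphere protects the resorcinolate from autoxidation.

Step 5
Reactants: 12 2-methyl-5-nonadecylbenzene-1,3-diol
Product: 13 Capiquinone C (2-hydroxy-3-methyl-6-nonadecyl-1,4-benzoquinone)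
Conditions: (KSO3)2NO (3 equiv), KH2PO4 buffer, H2O/CH2Cl2, methyltrioctylammonium chloride (cat.), rt; then dilute HCl
Reagents that add atoms: potassium nitrosodisulfonate, [K+].[K+].[O]N(S(=O)(=O)[O-])S(=O)(=O)[O-]
Why: Teuber oxidation; the phenoxyl radical is trapped by a second nitrosodisulfonate radical para to one hydroxyl and loss of imidodisulfonate should give the para-quinone that keeps the other hydroxyl, and since position 2 is blocked and the two ring CH positions of 12 are equivalent by symmetry, a single hydroxyquinone can form.

**Compound list**

1 | 1-bromononadecane | CCCCCCCCCCCCCCCCCCCBr | starting material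
2 | lithium acetylide ethylenediamine complex | [Li+].[C-]#C.NCCN | starting material
3 | henicos-1-yne | CCCCCCCCCCCCCCCCCCCC#C | intermediate
4 | N-methoxy-N-methylpropanamide | CCC(=O)N(C)OC | starting material
5 | (henicos-1-yn-1-yl)lithium, formed in the flask | CCCCCCCCCCCCCCCCCCCC#C[Li] | intermediate
6 | lithium 3-[methoxy(methyl)amino]tetracos-4-yn-3-olate, formed in the flask | CCCCCCCCCCCCCCCCCCCC#CC(CC)([O-])N(C)OC.[Li+] | intermediate
7 | tetracos-4-yn-3-one | CCCCCCCCCCCCCCCCCCCC#CC(=O)CC | intermediate
8 | dimethyl malonate | COC(=O)CC(=O)OC | starting material
9 | dimethyl 2-[(4Z)-3-oxotetracos-4-en-5-yl]propanedioate, formed in the flask as its sodium enolate | CCCCCCCCCCCCCCCCCCC/C(=C/C(=O)CC)C(C(=O)OC)C(=O)OC | intermediate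
10 | methyl 2,4-dihydroxy-3-methyl-6-nonadecylbenzoate | CCCCCCCCCCCCCCCCCCCc1cc(O)c(C)c(O)c1C(=O)OC | intermediate
11 | 2,4-dihydroxy-3-methyl-6-nonadecylbenzoic acid, formed in the flask | CCCCCCCCCCCCCCCCCCCc1cc(O)c(C)c(O)c1C(=O)O | intermediate
12 | 2-methyl-5-nonadecylbenzene-1,3-diol | CCCCCCCCCCCCCCCCCCCc1cc(O)c(C)c(O)c1 | intermediate
13 | Capiquinone C, 2-hydroxy-3-methyl-6-nonadecyl-1,4-benzoquinone | CCCCCCCCCCCCCCCCCCCC1=CC(=O)C(C)=C(O)C1=O | target

**Step count and risks**

Total step count: 5. Longest linear sequence: 5.

Step 3 is the most likely to fail. The Michael adduct may close through the enolate oxygen to a 2-pyranone instead of through carbon, or the ynone may be consumed by base-induced isomerization before conjugate addition. The fallback runs the same annulation at the enone oxidation level, where neither process interferes, and aromatizes afterwards. Setting out from 7, semi-hydrogenation (H2, Pd/CaCO3 poisoned with Pb(OAc)2, quinoline, hexane) should give (Z)-tetracos-4-en-3-one F1; the alkene geometry is irrelevant for the conjugate addition. Its Michael–Claisen reaction with 8 (NaOMe, MeOH, reflux) should give racemic methyl trans-2-hydroxy-3-methyl-6-nonadecyl-4-oxocyclohex-2-ene-1-carboxylate F2. Dehydrogenation with DDQ (dioxane, reflux) should then erase both stereocentres and rejoin the route at 10.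

Step 5 is the second risk. The waxy substrate may have poor contact with the water-soluble radical salt, so the oxidation may stall, and radical coupling or over-oxidation of the electron-rich ring may compete. The fallback introduces the oxygen by an ionic sequence. Setting out from 12, Vilsmeier–Haack formylation (POCl3, DMF, 0 °C → rt; aq. NaOAc) should give 2,4-dihydroxy-3-methyl-6-nonadecylbenzaldehyde F3. Dakin oxidation (H2O2, NaOH, THF/H2O, 0 °C, argon; then acid) should give 3-methyl-6-nonadecylbenzene-1,2,4-triol F4 with loss of formate. Dehydrogenation of F4 with Ag2O in Et2O should return to the route at 13.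

Step 4 is the third risk. Saponification of the doubly ortho-substituted, hydrogen-bonded ester may be too slow, and the resorcinolate may autoxidize under hot alkali. The fallback changes the auxiliary ester so that no basic hydrolysis is needed. Setting out from 7, the annulation would be run with tert-butyl methyl malonate (KOtBu, t-BuOH/THF, reflux), in which the enolate should attack the less hindered methyl ester, to give tert-butyl 2,4-dihydroxy-3-methyl-6-nonadecylbenzoate F5. Treatment with TFA in CH2Cl2 at 40 °C should cleave the tert-butyl ester and decarboxylate the acid, returning to the route at 12.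

**Further compounds**

F1 | step 3 | (Z)-tetracos-4-en-3-one | CCCCCCCCCCCCCCCCCCC/C=C\C(=O)CC
F2 | step 3 | methyl trans-2-hydroxy-3-methyl-6-nonadecyl-4-oxocyclohex-2-ene-1-carboxylate (racemic, one enantiomer drawn) | CCCCCCCCCCCCCCCCCCC[C@@H]1CC(=O)C(C)=C(O)[C@H]1C(=O)OC
F3 | step 5 | 2,4-dihydroxy-3-methyl-6-nonadecylbenzaldehyde | CCCCCCCCCCCCCCCCCCCc1cc(O)c(C)c(O)c1C=O
F4 | step 5 | 3-methyl-6-nonadecylbenzene-1,2,4-triol | CCCCCCCCCCCCCCCCCCCc1cc(O)c(C)c(O)c1O
F5 | step 4 | tert-butyl 2,4-dihydroxy-3-methyl-6-nonadecylbenzoate | CCCCCCCCCCCCCCCCCCCc1cc(O)c(C)c(O)c1C(=O)OC(C)(C)C
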